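## Structural features

The target is an achiral isoflavone: benzo ring A is fused to the γ-pyrone ring C (O1, C2, C3, C4, C4a, C8a), and ring B is attached through the C3–C1' bond. Rings A and B are both 1,3-dioxygenated, and each carries a 3-methylbut-2-enyl (prenyl) group on the carbon between its two oxygens: C6 between C5–OH and C7–OH, C3' between C2'–OH and C4'–OH. There is no stereocentre and no alkene geometry, because each side-chain alkene ends in two methyl groups. The fragile elements are the two prenyl groups ortho to phenols (acid closes them to 2,2-dimethylchromans; oxidants, electrophilic halogen or divalent palladium give chromenes or dihydrofurans; hydrogenation saturates them), the pyrone C2 towards hydroxide, and the electron-rich polyphenol towards air. The real difficulty is regiochemical and tactical: prenyl must sit at C6 and not C8, at C3' and not C5', and both chains must survive the building of ring C and the unmasking of four phenols. The key step uses the fact that C2'–C3'–C4' of ring B, with carbon on C3', is the enol pattern of a 2-alkylcyclohexane-1,3-dione. Sulcatone maps onto C5', C4', C3' and the intact prenyl chain; dimethyl itaconate maps onto C6', C1', C2' and a two-carbon arm on C1' that becomes C3 and C4. On ring A, O1 stands para to C6, so a 3,5-dioxygenated 4-prenylphenol with a mirror plane through C1 and C4 makes the C6/C8 question disappear.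

## Logic of the disconnections

23 ⇒ 22. The four phenolic O–H bonds are traced back to O–CH2OCH3 acetals. These survive organolithium reagents, amide acetals and base, which the earlier steps need. The gain is that no free phenol sits next to a prenyl group until the last step. The demand is that acetal cleavage must be faster than protonation of either side-chain alkene.

22 ⇒ 20. O1–C2 and C2–C3 are cut and C2 is removed as a one-carbon unit at the formate level. Inserting this carbon between a single free phenol and an activated methylene needs no strong acid and no defined enol-ether geometry; an enol-ether-first order with a later acylation at C4a would need one or the other. Ring C disappears. The demand is that 20 has exactly one free hydroxyl ortho to the carbonyl, on the carbon para to the prenyl-bearing carbon; otherwise the 8-prenyl isomer would also form.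

20 ⇒ 10 + 18. C4–C4a is cut. The acyl carbon comes as the N-methoxy-N-methylamide of 10, and C4a comes as a carbon–metal bond generated from the C–I bond of 18 through 19. This divides the molecule into two halves of equal size, and the iodine marks the carbon ortho to the only free hydroxyl before the halves meet. The demands are halogen–metal exchange faster than any proton abstraction, addition faster than enolisation of the acidic CH2 of 10, and an acyl donor that stops at the ketone.

18 ⇒ 17. The C–I bond is cut. In 17 the para position is blocked and the two ortho positions are equivalent, so only one monoiodide can form. The demand is an iodine source that attacks the phenol ring and not the alkene.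

17 ⇒ 15. The C–O bond para to the prenyl group is cut, through the C–B bond of 16. That carbon carries the only aromatic C–H of 15 without an ortho substituent, so a sterically governed C–H borylation finds it. The three oxygens of ring A never have to be told apart. The demand is a catalyst that leaves the trisubstituted alkene alone.

15 ⇒ 12 + 13, and 12 ⇒ 11. The aryl–CH2 bond between the two acetal oxygens is cut, through 14, and then the two O–CH2 bonds. The position between two coordinating oxygens is the one that directed metalation selects. The demand is allylation at the primary carbon of 13 without allylic transposition.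

10 ⇒ 9 ⇒ 8. The amide C–N bond is traced back to the methyl ester and the two acetal O–C bonds to the free resorcinol. These are functional-group changes only; the carbon skeleton of ring B with its arm is already complete in 8.

8 ⇒ 5. Two hydrogens are added back across the ring, through 7 and 6. The aromatic ring becomes the enolised cyclohexane-1,3-dione, in which C3' already lies between the two oxygens. The demand on the forward step is an oxidant that takes two hydrogens from the ring without touching the prenyl group, which excludes halogen, divalent palladium and hot Pd/C.

5 ⇒ 1 + 2 (key disconnection). C2'–C3' is cut in a retro-Claisen sense to give 4, and C5'–C6' in a retro-Michael sense to give 3 (from 1) and 2. Two bonds and ring B come from two purchased compounds, and prenyl is placed on C3' by construction. The constitutions and locants of 1, 2, 4 and 5 were checked against one another and need no correction. The analysis of ring closure is extended in one respect: besides the six- and seven-membered modes, a five-membered closure of C5' onto the arm ester exists. The improvement in how the precursor is used follows from this: 1 enters as its preformed kinetic enolate 3, and the Claisen stage is run under equilibrating methoxide so that a wrong closure can revert.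

## Other disconnections considered

Alternative 1: The cut is at C6–CH2 and C3'–CH2; both chains are traced back to 1,1-dimethylallyl ethers on O5 and O2' of A2. In the forward sense A2 would be heated so that two aromatic Claisen rearrangements give A1, each chain arriving with allylic inversion as a normal prenyl group, and acid would then take A1 to 23.
- In its favour: each ether oxygen has one free ortho carbon only (C6 for O5, C3' for O2'), the step is neutral and pericyclic, both chains are installed in one operation, and no ring has to be dehydrogenated.
- Against it here: O5 is chelated to the C4 carbonyl and O2' is flanked by ring C, so making the two tertiary ethers of A2 would cost further operations. Tertiary aryl allyl ethers can also lose their C5 chain on heating. The dienone formed at C6 can pass the chain on to C8 by a Cope shift before it enolises. In A1, two phenols are already free beside prenyl groups while two acetals still await acid.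
- Comparison: on late, simultaneous introduction of both chains and on freedom from any oxidation-state change the alternative is the better plan. On step count the two are about equal. The chosen plan is stronger in that both prenyl positions are fixed by construction (C3' by the skeleton of 1, C6 by the symmetry of 17) and not by relative rates.

Alternative 2: The cut is at O1–C8a and C4–C4a. In the forward sense fluoride would release an aryne from the ortho-silylaryl triflate A5. The enolate oxygen of the α-formyl ester A4 would add at C8a, and the aryl anion at C4a would close onto the ester to give A3, which is the same compound as 22.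
- In its favour: two bonds of ring C form in one flask without acid or organolithium, the C5 acetal polarises the aryne in the required sense, A4 would come from 9 by one formylation, and the last step would be shared.
- Against it here: A5 needs several operations beyond 17. Stabilised enolates of 1,3-dicarbonyl compounds tend to add to arynes through carbon, which leads to insertion into the C–C(=O) bond. The aryne can undergo ene reaction with the trisubstituted alkenes. Only the enolate geometry with oxygen cis to the ester can close.
- Comparison: in bond economy of the ring C event the alternative is better (two steps from 9 against three). On total step count it is equal or slightly longer because of A5. On predictability of chemoselectivity the chosen plan is stronger, since the amide stops at the ketone and only one hydroxyl can cyclise. On the final deprotection the two are equal.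

Alternative 3: The cut is in the side chains; each prenyl group is traced back to an allyl group in A7. In the forward sense the second-generation Grubbs catalyst in excess A8 would exchange each terminal CH2 for C(CH3)2 to give A6, and mild base would remove the four acetates to give 23.
- In its favour: allyl groups are far less prone to acid cyclisation than prenyl, so the core could be made with classical acid-mediated chemistry. Allyl can be placed by O-allylation and Claisen rearrangement onto a single free ortho carbon in each ring. The acetates are removed under conditions that are harmless to prenyl.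
- Against it here: two metathesis events must both go to completion, ruthenium hydrides can shift allyl to propenyl so that a carbon is then lost, the C5 acetate peri to the carbonyl is labile, and the exchange adds late steps.
- Comparison: on the final deprotection and on acid tolerance of the intermediates the alternative is clearly the better plan. On regiocontrol at C3' and C6 the two are equal. On step count it is somewhat longer. The chosen plan carries finished prenyl groups from the first step of each branch, which saves the exchange but obliges every later step to be acid-free.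

Key step: step 1

Remark: primed locants refer to ring B and unprimed ones to the chromone. Ring A is taken from resorcinol and its third oxygen is introduced by C–H oxidation, so that three equivalent hydroxyls never have to be differentiated.

## Steps

Step 1
Reactants: 1 6-methylhept-5-en-2-one (sulcatone); 2 dimethyl itaconate
Product: 5 methyl 2-[2,4-dioxo-3-(3-methylbut-2-enyl)cyclohexyl]acetate (racemic; enol form), via lithium enolate 3 (not isolated), via keto diester 4 (not isolated)
Conditions: LiN(iPr)2 (1.1 equiv), THF, −78 °C; 2 (0.9 equiv), −78 → −20 °C; NaOMe (2 equiv), MeOH, 65 °C; aq. HCl to pH 3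
Reagents that add atoms: none
Why: Deprotonation of 1 by LiN(iPr)2 at −78 °C, with the ketone added to the base, is irreversible and takes the methyl proton, so 3 carries its charge on the future C5'; 3 adds to the unsubstituted alkene terminus of 2 (Michael addition, C5'–C6') and the resulting ester enolate is quenched by proton exchange to the keto diester 4. Under methoxide 4 enolises towards C3', and this enolate attacks the ester carbon on C1' in a 6-(enolendo)-exo-trig Claisen condensation (C2'–C3'); loss of methoxide and deprotonation of the new 1,3-dione to its vinylogous carboxylate make the closure irreversible. The closest known reaction type is the base-mediated Michael–Claisen annulation of methyl ketones with acrylates, that is, cyclisation of a δ-keto ester to a cyclohexane-1,3-dione. The only new stereocentre, C1', forms without control as a racemate and is of no concern because step 2 makes it trigonal. Three selectivities are needed: methyl over methylene enolate (kinetic deprotonation, no free ketone present), conjugate addition over proton abstraction from the acidic CH2 of 2 (low temperature, lithium enolate, acceptor added slowly), and six-membered over five- or seven-membered closure. The seven-membered mode (C3' onto the arm ester) is slow for ring-size reasons; the five-membered mode (C5' onto the arm ester) is a real competitor, but its product, a 2-acylcyclopentanone, should be reopened by hot methoxide at the strained ring carbonyl and returned to 4, whereas the enolate of 5 is inert, so the equilibrating medium should funnel material into 5.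

Step 2
Reactants: 5 methyl 2-[2,4-dioxo-3-(3-methylbut-2-enyl)cyclohexyl]acetate
Product: 8 methyl 2-[2,4-dihydroxy-3-(3-methylbut-2-enyl)phenyl]acetate, via bis(silyl) dienol ether 6 (not isolated), via bis(silyl) aryl ether 7 (not isolated)
Conditions: Me3SiOTf (2.5 equiv), Et3N (3.5 equiv), CH2Cl2, 0 °C; pentane, filtration; DDQ (1.05 equiv), toluene, 0 → 25 °C; K2CO3 (0.2 equiv), MeOH, 0 °C
Reagents that add atoms: none
Why: Soft enolisation turns the enolised dione into a 1,3-bis(silyloxy)cyclohexa-1,3-diene (either regioisomer serves), which DDQ should dehydrogenate to the arene by hydride abstraction and proton loss, the known silyl dienol ether/DDQ aromatisation of cyclohexenones. No free phenol is present while the oxidant is, the isolated trisubstituted alkene is not a substrate at this temperature, and the aryl silyl ethers are methanolysed at the end.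

Step 3
Reactants: 8 methyl 2-[2,4-dihydroxy-3-(3-methylbut-2-enyl)phenyl]acetate
Product: 9 methyl 2-[2,4-bis(methoxymethoxy)-3-(3-methylbut-2-enyl)phenyl]acetate
Conditions: MOMCl (3 equiv), iPr2NEt (4 equiv), Bu4NI (5 mol %), CH2Cl2, 0 → 40 °C
Reagents that add atoms: chloromethyl methyl ether (MOMCl), COCCl
Why: Williamson-type O-alkylation of both phenols gives the bis-acetal; the amine base is too weak to enolise the ester, and early capping of the C2' hydroxyl removes the option of lactonisation onto the arm.

Step 4
Reactants: 9 methyl 2-[2,4-bis(methoxymethoxy)-3-(3-methylbut-2-enyl)phenyl]acetate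
Product: 10 2-[2,4-bis(methoxymethoxy)-3-(3-methylbut-2-enyl)phenyl]-N-methoxy-N-methylacetamide
Conditions: MeNH(OMe)·HCl (1.5 equiv), iPrMgCl (3 equiv), THF, −20 → 0 °C
Reagents that add atoms: N,O-dimethylhydroxylamine hydrochloride, CNOC.Cl
Why: Aminolysis of the methyl ester by the magnesium amide ClMgN(OMe)Me (Weinreb amide formation from an ester) outpaces enolisation at −20 °C; acetals and alkene are inert to the reagent.

Step 5
Reactants: 11 resorcinol
Product: 12 1,3-bis(methoxymethoxy)benzene
Conditions: NaH (2.4 equiv), MOMCl (2.4 equiv), DMF, 0 → 25 °C
Reagents that add atoms: chloromethyl methyl ether (MOMCl), COCCl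
Why: Williamson etherification of both phenoxides; the acetals serve later as protecting groups and as directing groups for metalation.

Step 6
Reactants: 12 1,3-bis(methoxymethoxy)benzene; 13 prenyl bromide (1-bromo-3-methylbut-2-ene)
Product: 15 1,3-bis(methoxymethoxy)-2-(3-methylbut-2-enyl)benzene, via aryllithium 14 (not isolated)
Conditions: n-BuLi (1.1 equiv), THF, 0 → 25 °C; CuI (10 mol %), 13 (1.2 equiv), −78 → 25 °C
Reagents that add atoms: none
Why: Directed ortho-metalation takes the proton between the two coordinating acetal oxygens, and copper-catalysed allylation of the aryllithium at the primary carbon of 13 (SN2) should give the linear prenyl arene.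

Step 7
Reactants: 15 1,3-bis(methoxymethoxy)-2-(3-methylbut-2-enyl)benzene
Product: 17 3,5-bis(methoxymethoxy)-4-(3-methylbut-2-enyl)phenol, via arylboronate 16 (not isolated)
Conditions: [Ir(OMe)(cod)]2 (1.5 mol %), 4,4'-di-tert-butyl-2,2'-bipyridine (3 mol %), B2pin2 (1.0 equiv), THF, 65 °C; then NaOH (aq), H2O2 (30%), 0 → 25 °C
Reagents that add atoms: hydrogen peroxide, OO
Why: Iridium-catalysed arene C–H borylation is governed by sterics, and C5–H is the only aromatic C–H of 15 without an ortho substituent. Oxidation of the C–B bond with basic peroxide (1,2-shift of aryl from boron to oxygen) then gives the phenol para to the prenyl group, and the unactivated alkene is not epoxidised by basic H2O2.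

Step 8
Reactants: 17 3,5-bis(methoxymethoxy)-4-(3-methylbut-2-enyl)phenol
Product: 18 2-iodo-3,5-bis(methoxymethoxy)-4-(3-methylbut-2-enyl)phenol
Conditions: N-iodosuccinimide (1.0 equiv), MeCN, −20 → 0 °C, dark
Reagents that add atoms: N-iodosuccinimide, O=C1CCC(=O)N1I
Why: Electrophilic aromatic iodination of a phenol whose para position is blocked and whose two ortho positions are equivalent can give one monoiodide only; the trioxygenated ring is far more nucleophilic than the side-chain alkene.

Step 9
Reactants: 18 2-iodo-3,5-bis(methoxymethoxy)-4-(3-methylbut-2-enyl)phenol; 10 2-[2,4-bis(methoxymethoxy)-3-(3-methylbut-2-enyl)phenyl]-N-methoxy-N-methylacetamide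
Product: 20 1-[6-hydroxy-2,4-bis(methoxymethoxy)-3-(3-methylbut-2-enyl)phenyl]-2-[2,4-bis(methoxymethoxy)-3-(3-methylbut-2-enyl)phenyl]ethan-1-one, via dilithio phenoxide 19 (not isolated)
Conditions: t-BuLi (3.1 equiv), THF, −78 °C; 10 (0.9 equiv), −78 → −20 °C; aq. NH4Cl
Reagents that add atoms: none
Why: After deprotonation of the phenol, iodine–lithium exchange is faster than any C–H deprotonation and places lithium on the future C4a; addition to the N-methoxy-N-methylamide gives a chelated tetrahedral adduct that collapses to the ketone only on work-up (Weinreb ketone synthesis), so no tertiary alcohol can form. The phenoxide oxygen becomes the single free hydroxyl ortho to the carbonyl.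

Step 10
Reactants: 20 1-[6-hydroxy-2,4-bis(methoxymethoxy)-3-(3-methylbut-2-enyl)phenyl]-2-[2,4-bis(methoxymethoxy)-3-(3-methylbut-2-enyl)phenyl]ethan-1-one
Product: 22 5,7-bis(methoxymethoxy)-3-[2,4-bis(methoxymethoxy)-3-(3-methylbut-2-enyl)phenyl]-6-(3-methylbut-2-enyl)chromen-4-one, via enaminone 21 (not isolated)
Conditions: Me2NCH(OMe)2 (3 equiv), toluene, 80 °C; AcOH (cat.), 25 °C
Reagents that add atoms: N,N-dimethylformamide dimethyl acetal, COC(OC)N(C)C
Why: The amide acetal condenses at the methylene activated by ketone and aryl to give enaminone 21, and the ortho hydroxyl adds to the enaminone carbon with loss of dimethylamine (6-endo-trig addition–elimination), the classical deoxybenzoin route to isoflavones. Since only one hydroxyl is free, only the 6-prenyl isomer can form.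

Step 11
Reactants: 22 5,7-bis(methoxymethoxy)-3-[2,4-bis(methoxymethoxy)-3-(3-methylbut-2-enyl)phenyl]-6-(3-methylbut-2-enyl)chromen-4-one
Product: 23 5,7-dihydroxy-3-[2,4-dihydroxy-3-(3-methylbut-2-enyl)phenyl]-6-(3-methylbut-2-enyl)chromen-4-one
Conditions: HCl (2 M aq)/MeOH 1:5, 40 °C
Reagents that add atoms: none
Why: Acid-catalysed acetal exchange transfers the four methoxymethyl groups to methanol; at this acid strength and temperature oxocarbenium formation from the acetals should be faster than protonation of the trisubstituted alkenes, and no stereocentre is involved.

## Compound list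

1 | 6-methylhept-5-en-2-one (sulcatone) | CC(=O)CCC=C(C)C | starting material
2 | dimethyl itaconate (dimethyl 2-methylidenebutanedioate) | C=C(CC(=O)OC)C(=O)OC | starting material
3 | lithium 6-methylhepta-1,5-dien-2-olate (kinetic enolate of 1) | C=C([O-])CCC=C(C)C.[Li+] | intermediate
4 | dimethyl 2-(7-methyl-3-oxooct-6-en-1-yl)butanedioate (racemic) | COC(=O)CC(CCC(=O)CCC=C(C)C)C(=O)OC | intermediate
5 | methyl 2-[2,4-dioxo-3-(3-methylbut-2-enyl)cyclohexyl]acetate (racemic, enol form) | COC(=O)CC1CCC(O)=C(CC=C(C)C)C1=O | intermediate
6 | methyl 2-[3-(3-methylbut-2-enyl)-2,4-bis(trimethylsilyloxy)cyclohexa-2,4-dien-1-yl]acetate (racemic; one of two regioisomeric dienes drawn) | COC(=O)CC1CC=C(O[Si](C)(C)C)C(CC=C(C)C)=C1O[Si](C)(C)C | intermediate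
7 | methyl 2-[3-(3-methylbut-2-enyl)-2,4-bis(trimethylsilyloxy)phenyl]acetate | COC(=O)Cc1ccc(O[Si](C)(C)C)c(CC=C(C)C)c1O[Si](C)(C)C | intermediate
8 | methyl 2-[2,4-dihydroxy-3-(3-methylbut-2-enyl)phenyl]acetate | COC(=O)Cc1ccc(O)c(CC=C(C)C)c1O | intermediate
9 | methyl 2-[2,4-bis(methoxymethoxy)-3-(3-methylbut-2-enyl)phenyl]acetate | COCOc1ccc(CC(=O)OC)c(OCOC)c1CC=C(C)C | intermediate
10 | 2-[2,4-bis(methoxymethoxy)-3-(3-methylbut-2-enyl)phenyl]-N-methoxy-N-methylacetamide | COCOc1ccc(CC(=O)N(C)OC)c(OCOC)c1CC=C(C)C | intermediate
11 | resorcinol (benzene-1,3-diol) | Oc1cccc(O)c1 | starting material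
12 | 1,3-bis(methoxymethoxy)benzene | COCOc1cccc(OCOC)c1 | intermediate
13 | prenyl bromide (1-bromo-3-methylbut-2-ene) | CC(C)=CCBr | starting material
14 | [2,6-bis(methoxymethoxy)phenyl]lithium | [Li]c1c(OCOC)cccc1OCOC | intermediate
15 | 1,3-bis(methoxymethoxy)-2-(3-methylbut-2-enyl)benzene | COCOc1cccc(OCOC)c1CC=C(C)C | intermediate
16 | 2-[3,5-bis(methoxymethoxy)-4-(3-methylbut-2-enyl)phenyl]-4,4,5,5-tetramethyl-1,3,2-dioxaborolane | COCOc1cc(B2OC(C)(C)C(C)(C)O2)cc(OCOC)c1CC=C(C)C | intermediate
17 | 3,5-bis(methoxymethoxy)-4-(3-methylbut-2-enyl)phenol | COCOc1cc(O)cc(OCOC)c1CC=C(C)C | intermediate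
18 | 2-iodo-3,5-bis(methoxymethoxy)-4-(3-methylbut-2-enyl)phenol | COCOc1cc(O)c(I)c(OCOC)c1CC=C(C)C | intermediate
19 | lithium 2-lithio-3,5-bis(methoxymethoxy)-4-(3-methylbut-2-enyl)phenolate | [Li]c1c([O-])cc(OCOC)c(CC=C(C)C)c1OCOC.[Li+] | intermediate
20 | 1-[6-hydroxy-2,4-bis(methoxymethoxy)-3-(3-methylbut-2-enyl)phenyl]-2-[2,4-bis(methoxymethoxy)-3-(3-methylbut-2-enyl)phenyl]ethan-1-one | COCOc1cc(O)c(C(=O)Cc2ccc(OCOC)c(CC=C(C)C)c2OCOC)c(OCOC)c1CC=C(C)C | intermediate
21 | 3-(dimethylamino)-1-[6-hydroxy-2,4-bis(methoxymethoxy)-3-(3-methylbut-2-enyl)phenyl]-2-[2,4-bis(methoxymethoxy)-3-(3-methylbut-2-enyl)phenyl]prop-2-en-1-one (alkene geometry not defined) | COCOc1cc(O)c(C(=O)C(=CN(C)C)c2ccc(OCOC)c(CC=C(C)C)c2OCOC)c(OCOC)c1CC=C(C)C | intermediate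
22 | 5,7-bis(methoxymethoxy)-3-[2,4-bis(methoxymethoxy)-3-(3-methylbut-2-enyl)phenyl]-6-(3-methylbut-2-enyl)chromen-4-one | COCOc1ccc(-c2coc3cc(OCOC)c(CC=C(C)C)c(OCOC)c3c2=O)c(OCOC)c1CC=C(C)C | intermediate
23 | 5,7-dihydroxy-3-[2,4-dihydroxy-3-(3-methylbut-2-enyl)phenyl]-6-(3-methylbut-2-enyl)chromen-4-one (achiral) | CC(C)=CCc1c(O)ccc(-c2coc3cc(O)c(CC=C(C)C)c(O)c3c2=O)c1O | target

## Step count and least certain steps

Total: 11 steps. Longest linear sequence: 7 steps (1, 2, 3, 4, 9, 10, 11; the ring A branch 5, 6, 7, 8, 9, 10, 11 is equally long).

Step 1 (key step). The most likely failure is partition at the Claisen stage. Compound 4 is at once a δ-keto ester (through C3' and the ester on C1') and an ε-keto ester (through C5' and the arm ester), and the five-membered closure onto the unbranched arm ester may be kinetically faster than the wanted one onto the branched ester. The route relies on hot methoxide to reopen the cyclopentanone; exocyclic cleavage of that by-product would waste material. A second weakness lies in the Michael stage: 3 may abstract a proton from the acidic CH2 of 2 and isomerise the acceptor to the unreactive conjugated diester. Fallback, giving up the annulation for ring B: 15 is lithiated ortho to an acetal oxygen (s-BuLi, TMEDA, THF, −78 °C) and quenched with I2 to give 1-iodo-2,4-bis(methoxymethoxy)-3-(3-methylbut-2-enyl)benzene F1. Negishi-type coupling of F1 with the Reformatsky reagent BrZnCH2CO2Me under a zerovalent palladium catalyst (Pd2(dba)3, XPhos, THF, 60 °C) gives 9, where the route is rejoined.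

Step 2. The most likely failure is incomplete second silylation, so that a mono-silyl vinylogous ester meets the oxidant; alternatively the quinone may add to the siloxydiene as a dienophile, or hydride may be abstracted from the benzylic–allylic CH2 once the arene exists. Fallback by enolate selenation: 5 is treated with LiN(iPr)2 (2.2 equiv, THF, −78 °C; the first equivalent is consumed by the acidic enol) and PhSeBr. The ester enolate, as the last-formed and most basic site, is selenated to give methyl 2-[2,4-dioxo-3-(3-methylbut-2-enyl)cyclohexyl]-2-(phenylselanyl)acetate F2. NaIO4 (aq. THF) oxidises the selenide, and syn-elimination gives methyl 2-[2,4-dioxo-3-(3-methylbut-2-enyl)cyclohexylidene]acetate F3, an isomer of the arene, which Et3N tautomerises to 8, where the route is rejoined.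

Step 7. The most likely failure is reaction at the side chain during borylation: hydroboration of the alkene by the pinacolborane formed, or double-bond migration through iridium hydrides. Fallback by introducing the oxygen before the alkene: 12 is borylated and oxidised under the same conditions (its C5–H is again the only one without an ortho substituent) to give 3,5-bis(methoxymethoxy)phenol F4. iPr3SiCl and imidazole give [3,5-bis(methoxymethoxy)phenoxy]tri(propan-2-yl)silane F5. Metalation between the two acetal oxygens (n-BuLi, THF, 0 °C) and CuI-catalysed allylation with 13 give [3,5-bis(methoxymethoxy)-4-(3-methylbut-2-enyl)phenoxy]tri(propan-2-yl)silane F6, and Bu4NF gives 17, where the route is rejoined.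

Step 9. The most likely failure is proton transfer instead of addition: the hindered and basic 19 may remove a benzylic proton next to the amide carbonyl of 10, which would return 17 and 10 on work-up. Fallback with a more electrophilic partner: 10 is reduced with iBu2AlH (THF, −78 °C) to 2-[2,4-bis(methoxymethoxy)-3-(3-methylbut-2-enyl)phenyl]acetaldehyde F7. Addition of 19 to F7 at −78 °C, where carbonyl addition to an aldehyde is much faster than its enolisation, gives racemic 2-{2-[2,4-bis(methoxymethoxy)-3-(3-methylbut-2-enyl)phenyl]-1-hydroxyethyl}-3,5-bis(methoxymethoxy)-4-(3-methylbut-2-enyl)phenol F8. MnO2 (CH2Cl2, 25 °C) oxidises the benzylic alcohol to 20, where the route is rejoined.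

Step 11. The most likely failure is protonation of a side-chain alkene and capture of the tertiary cation by a neighbouring phenol as soon as it is freed (O5 or O7 onto the C6 chain, O2' or O4' onto the C3' chain), that is, chroman formation competing with cleavage of the last acetals. Fallback by aprotic acetal cleavage: 22 is treated with Me3SiOTf and 2,2'-bipyridyl (CH2Cl2, 0 °C), which converts aryl methoxymethyl ethers through pyridinium intermediates into aryl silyl ethers, to give 3-[3-(3-methylbut-2-enyl)-2,4-bis(trimethylsilyloxy)phenyl]-6-(3-methylbut-2-enyl)-5,7-bis(trimethylsilyloxy)chromen-4-one F9. Water (or KF in MeOH) hydrolyses F9 to 23 without a Brønsted acid.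

## Further compounds

F1 | step 1 | 1-iodo-2,4-bis(methoxymethoxy)-3-(3-methylbut-2-enyl)benzene | COCOc1ccc(I)c(OCOC)c1CC=C(C)C
F2 | step 2 | methyl 2-[2,4-dioxo-3-(3-methylbut-2-enyl)cyclohexyl]-2-(phenylselanyl)acetate (mixture of diastereomers, enol form) | COC(=O)C([Se]c1ccccc1)C1CCC(O)=C(CC=C(C)C)C1=O
F3 | step 2 | methyl 2-[2,4-dioxo-3-(3-methylbut-2-enyl)cyclohexylidene]acetate (enol form, alkene geometry not defined) | COC(=O)C=C1CCC(O)=C(CC=C(C)C)C1=O
F4 | step 7 | 3,5-bis(methoxymethoxy)phenol | COCOc1cc(O)cc(OCOC)c1
F5 | step 7 | [3,5-bis(methoxymethoxy)phenoxy]tri(propan-2-yl)silane | COCOc1cc(O[Si](C(C)C)(C(C)C)C(C)C)cc(OCOC)c1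
F6 | step 7 | [3,5-bis(methoxymethoxy)-4-(3-methylbut-2-enyl)phenoxy]tri(propan-2-yl)silane | COCOc1cc(O[Si](C(C)C)(C(C)C)C(C)C)cc(OCOC)c1CC=C(C)C
F7 | step 9 | 2-[2,4-bis(methoxymethoxy)-3-(3-methylbut-2-enyl)phenyl]acetaldehyde | COCOc1ccc(CC=O)c(OCOC)c1CC=C(C)C
F8 | step 9 | 2-{2-[2,4-bis(methoxymethoxy)-3-(3-methylbut-2-enyl)phenyl]-1-hydroxyethyl}-3,5-bis(methoxymethoxy)-4-(3-methylbut-2-enyl)phenol (racemic) | COCOc1cc(O)c(C(O)Cc2ccc(OCOC)c(CC=C(C)C)c2OCOC)c(OCOC)c1CC=C(C)C
F9 | step 11 | 3-[3-(3-methylbut-2-enyl)-2,4-bis(trimethylsilyloxy)phenyl]-6-(3-methylbut-2-enyl)-5,7-bis(trimethylsilyloxy)chromen-4-one | CC(C)=CCc1c(O[Si](C)(C)C)ccc(-c2coc3cc(O[Si](C)(C)C)c(CC=C(C)C)c(O[Si](C)(C)C)c3c2=O)c1O[Si](C)(C)C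
A1 | alternative 1 | 5-hydroxy-3-[2-hydroxy-4-(methoxymethoxy)-3-(3-methylbut-2-enyl)phenyl]-7-(methoxymethoxy)-6-(3-methylbut-2-enyl)chromen-4-one | CC(C)=CCc1c(OCOC)ccc(-c2coc3cc(OCOC)c(CC=C(C)C)c(O)c3c2=O)c1O
A2 | alternative 1 | 7-(methoxymethoxy)-3-[4-(methoxymethoxy)-2-(2-methylbut-3-en-2-yloxy)phenyl]-5-(2-methylbut-3-en-2-yloxy)chromen-4-one | C=CC(C)(C)Oc1cc(OCOC)ccc1-c1coc2cc(OCOC)cc(OC(C)(C)C=C)c2c1=O
A3 | alternative 2 | 5,7-bis(methoxymethoxy)-3-[2,4-bis(methoxymethoxy)-3-(3-methylbut-2-enyl)phenyl]-6-(3-methylbut-2-enyl)chromen-4-one (identical with 22) | COCOc1ccc(-c2coc3cc(OCOC)c(CC=C(C)C)c(OCOC)c3c2=O)c(OCOC)c1CC=C(C)C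
A4 | alternative 2 | methyl 2-[2,4-bis(methoxymethoxy)-3-(3-methylbut-2-enyl)phenyl]-3-oxopropanoate (racemic, in equilibrium with its enol) | COCOc1ccc(C(C=O)C(=O)OC)c(OCOC)c1CC=C(C)C
A5 | alternative 2 | 3,5-bis(methoxymethoxy)-4-(3-methylbut-2-enyl)-2-(trimethylsilyl)phenyl trifluoromethanesulfonate | COCOc1cc(OS(=O)(=O)C(F)(F)F)c([Si](C)(C)C)c(OCOC)c1CC=C(C)C
A6 | alternative 3 | 3-[2,4-diacetoxy-3-(3-methylbut-2-enyl)phenyl]-6-(3-methylbut-2-enyl)-4-oxochromene-5,7-diyl diacetate | CC(C)=CCc1c(OC(C)=O)ccc(-c2coc3cc(OC(C)=O)c(CC=C(C)C)c(OC(C)=O)c3c2=O)c1OC(C)=O
A7 | alternative 3 | 3-[2,4-diacetoxy-3-(prop-2-enyl)phenyl]-4-oxo-6-(prop-2-enyl)chromene-5,7-diyl diacetate | C=CCc1c(OC(C)=O)ccc(-c2coc3cc(OC(C)=O)c(CC=C)c(OC(C)=O)c3c2=O)c1OC(C)=O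
A8 | alternative 3 | 2-methylbut-2-ene | CC=C(C)C
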